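**Plan**

- Numbering: tetralin C1 (OH), C4 (aryl), C5 (OMe); naphthyl C1′ (link), C4′ (OH), C5′ (OMe). Ring A is the anisole ring of the tetralin, ring B its saturated ring, ring C the phenolic ring and ring D the methoxy ring of the naphthalene.
- Retrosynthesis: the C1 carbinol goes back to a tetralone; ring C is cut at C8a′–C1′ and C2′–C3′ into a tetralinyl silylalkyne and a 2-methoxybenzoyl sulfoxonium ylide; ring B is cut at C1–C8a (aryllithium acylation); the C4–alkynyl bond is cut back to a benzylidene Meldrum's acid.
- Forward: ring A arrives with 2-bromo-6-methoxybenzaldehyde; the chain is built (Knoevenagel, alkynylation, one-carbon homologation); ring B closes as the tetralone; ring C is annulated onto ring D; silicon and the ketal are removed; the ketone is reduced last.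
- Stereochemistry: C4 comes from ligand-controlled rhodium-catalysed conjugate alkynylation (step 2); C1 comes from catalyst-controlled transfer hydrogenation (step 11).
- Enabling feature: C4′ (OH), C4a′, C5′ (OMe) and C8a′ make up an o-anisoyl unit with a single free ortho C–H at the future C8a′, so ring C can be grown from an alkyne (C1′, C2′) and a one-carbon ylide (C3′).

Key step: step 9

Assumption: the (S)-configured bisphosphine is taken to give the (S)-adduct 5 in step 2; if the sense of induction is the reverse, the mirror-image ligand is used.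

**Route**

Step 1
Reactants: 1 2-bromo-6-methoxybenzaldehyde; 2 Meldrum's acid
Product: 3 5-(2-bromo-6-methoxybenzylidene)-2,2-dimethyl-1,3-dioxane-4,6-dione
Conditions: pyrrolidine (cat.), AcOH (cat.), toluene, rt
Reagents that add atoms: none
Why: Knoevenagel condensation of a non-enolisable aryl aldehyde with the acidic methylene of Meldrum's acid is routine, and the hindered aldehyde should stop at the mono-alkylidene.

Step 2
Reactants: 3 benzylidene Meldrum's acid; 4 ethynyltrimethylsilane
Product: 5 5-[(1S)-1-(2-bromo-6-methoxyphenyl)-3-(trimethylsilyl)prop-2-yn-1-yl]-2,2-dimethyl-1,3-dioxane-4,6-dione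
Conditions: Rh(acac)(C2H4)2 (cat.), (S)-3,5-Xyl-MeO-BIPHEP (cat.), 4 (excess), 1,4-dioxane, rt
Reagents that add atoms: none
Why: Rhodium-catalysed enantioselective conjugate alkynylation of arylidene Meldrum's acids with silylacetylenes is an established reaction in which the bisphosphine-bound alkynylrhodium adds to one face of the doubly activated alkene, which sets C4, while the silyl group curbs alkyne oligomerisation.

Step 3
Reactants: 5 alkynylated Meldrum's acid
Product: 7 (3S)-3-(2-bromo-6-methoxyphenyl)-5-(trimethylsilyl)pent-4-ynoic acid, via malonic acid 6 (not isolated)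
Conditions: DMF/H2O (10:1), 100 °C
Reagents that add atoms: water, O
Why: Hydrolytic opening of the Meldrum's acid ring and decarboxylation of the resulting malonic acid proceed under neutral conditions that spare the alkynylsilane and the non-enolisable C4 center.

Step 4
Reactants: 7 pentynoic acid
Product: 9 (4S)-4-(2-bromo-6-methoxyphenyl)-1-diazo-6-(trimethylsilyl)hex-5-yn-2-one, via mixed isobutyl carbonic anhydride 8 (not isolated)
Conditions: i-BuOCOCl, N-methylmorpholine, THF, −15 °C; then CH2N2, Et2O, 0 °C → rt
Reagents that add atoms: diazomethane, C=[N+]=[N-]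
Why: This is the first stage of an Arndt–Eistert homologation, in which diazomethane is acylated by a mixed anhydride under conditions too mild to affect the aryl bromide, the alkynylsilane or C4.

Step 5
Reactants: 9 diazoketone
Product: 11 (4S)-4-(2-bromo-6-methoxyphenyl)-N-methoxy-N-methyl-6-(trimethylsilyl)hex-5-ynamide, via ketene 10 (not isolated)
Conditions: hν (365 nm), MeNH(OMe), THF, rt
Reagents that add atoms: N,O-dimethylhydroxylamine, CNOC
Why: Photochemical Wolff rearrangement gives a ketene that the amine traps as the Weinreb amide; the migrating CH2 group leaves the neighbouring C4 center untouched, and the metal-free variant avoids silver-induced loss of the alkynyl silyl group.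

Step 6
Reactants: 11 Weinreb amide
Product: 14 (4R)-5-methoxy-4-[(trimethylsilyl)ethynyl]-3,4-dihydronaphthalen-1(2H)-one, via aryllithium 12 (not isolated), via lithium hemiaminal alkoxide 13 (not isolated)
Conditions: t-BuLi (2.1 equiv), THF, −78 °C; then aq. NH4Cl
Reagents that add atoms: none
Why: In this Parham cyclisation bromine–lithium exchange outruns deprotonation at −78 °C, the aryllithium closes ring B by 6-exo-trig attack on the Weinreb amide, and the chelated tetrahedral adduct prevents over-addition (the descriptor at C4 changes from S to R only because bromine is lost).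

Step 7
Reactants: 14 tetralone
Product: 15 (4′R)-5′-methoxy-4′-[(trimethylsilyl)ethynyl]-3′,4′-dihydro-2′H-spiro[1,3-dioxolane-2,1′-naphthalene]
Conditions: (TMSOCH2)2, TMSOTf (cat.), CH2Cl2, −78 °C → rt; pyridine quench
Reagents that add atoms: 1,2-bis(trimethylsilyloxy)ethane, C[Si](C)(C)OCCO[Si](C)(C)C
Why: Noyori ketalisation converts aryl ketones to dioxolanes under aprotic conditions that the alkynylsilane tolerates, and it masks the carbonyl group so that it cannot direct C–H metalation or acidify C4–H in the next step.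

Step 8
Reactants: 16 2-methoxybenzoyl chloride; 17 trimethylsulfoxonium iodide
Product: 19 2-(dimethyl-oxo-λ6-sulfanylidene)-1-(2-methoxyphenyl)ethan-1-one, via dimethylsulfoxonium methylide 18 (not isolated)
Conditions: 17, KOtBu, THF, reflux; then 16, 0 °C → rt
Reagents that add atoms: none
Why: Acylation of the Corey–Chaykovsky methylide by an aroyl chloride, followed by deprotonation with the excess base, is the standard route to stabilised β-keto sulfoxonium ylides.

Step 9
Reactants: 15 ketal-protected tetralinyl silylalkyne; 19 sulfoxonium ylide (excess)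
Product: 20 8-methoxy-4-[(4′R)-5′-methoxy-3′,4′-dihydro-2′H-spiro[1,3-dioxolane-2,1′-naphthalen]-4′-yl]-3-(trimethylsilyl)naphthalen-1-ol
Conditions: [Cp*RhCl2]2 (cat.), AgSbF6 (cat.), NaOAc (cat.), DCE, 80 °C
Reagents that add atoms: none
Why: Acetate-assisted cleavage of the only free ortho C–H of 19 by cationic Cp*-ligated trivalent rhodium gives a five-membered rhodacycle bound through the ylide carbon; alkyne 15 inserts into the aryl–rhodium bond (C8a′–C1′), the ylide carbon loses DMSO to become a rhodium carbene, the alkenyl group migrates onto it (C2′–C3′), and protonolysis with keto–enol tautomerisation releases the 1-naphthol. The closest known reaction type is the Cp*Rh-catalysed C–H annulation of aroyl sulfoxonium ylides with internal alkynes to 1-naphthols. Ring C closes as a formal [4+2] annulation, the six-membered ring arising when the seven-membered alkenyl rhodacycle contracts in the carbene migratory insertion. No stereocenter is formed, and C4 is safe because it is not enolisable while the ketone is masked. The step needs insertion with silicon on the rhodium-bound carbon so that the tetralinyl-bearing carbon bonds to C8a′; the α-silyl preference known for carbometalation of alkynylsilanes should secure this, the single ortho C–H of the anisoyl ring fixes the site of metalation and places OMe peri to the new OH, and the ketal keeps the tetralone carbonyl from acting as a second directing group.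

Step 10
Reactants: 20 silylated ketal naphthol
Product: 21 (4S)-4-(4-hydroxy-5-methoxynaphthalen-1-yl)-5-methoxy-3,4-dihydronaphthalen-1(2H)-one
Conditions: TFA, CH2Cl2, H2O (few equiv), 0 °C → rt
Reagents that add atoms: water, O
Why: Acid-mediated ipso-protodesilylation of the arylsilane (β-silicon-stabilised arenium ion, helped by relief of strain next to the tetralinyl group) and acid hydrolysis of the dioxolane occur together, and the ketone so formed is acid-stable and leaves C4 non-enolisable (the descriptor at C4 changes from R to S only because silicon is lost).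

Step 11
Reactants: 21 tetralone naphthol
Product: 22 (1S,4S)-4-(4-hydroxy-5-methoxynaphthalen-1-yl)-5-methoxy-1,2,3,4-tetrahydronaphthalen-1-ol
Conditions: RuCl(p-cymene)[(S,S)-TsDPEN] (cat.), HCO2H/Et3N (5:2), rt
Reagents that add atoms: none
Why: Noyori asymmetric transfer hydrogenation of 1-tetralones is strongly catalyst-controlled, so the (S,S)-catalyst should deliver hydride to the face that gives the (1S) alcohol, cis to the C4 aryl group, and it tolerates the free naphthol.

**Compound list**

1 | 2-bromo-6-methoxybenzaldehyde | COc1cccc(Br)c1C=O | starting material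
2 | Meldrum's acid (2,2-dimethyl-1,3-dioxane-4,6-dione) | CC1(C)OC(=O)CC(=O)O1 | starting material
3 | 5-(2-bromo-6-methoxybenzylidene)-2,2-dimethyl-1,3-dioxane-4,6-dione | COc1cccc(Br)c1C=C1C(=O)OC(C)(C)OC1=O | intermediate
4 | ethynyltrimethylsilane | C#C[Si](C)(C)C | starting material
5 | 5-[(1S)-1-(2-bromo-6-methoxyphenyl)-3-(trimethylsilyl)prop-2-yn-1-yl]-2,2-dimethyl-1,3-dioxane-4,6-dione | COc1cccc(Br)c1[C@H](C#C[Si](C)(C)C)C1C(=O)OC(C)(C)OC1=O | intermediate
6 | 2-[(1S)-1-(2-bromo-6-methoxyphenyl)-3-(trimethylsilyl)prop-2-yn-1-yl]propanedioic acid | COc1cccc(Br)c1[C@H](C#C[Si](C)(C)C)C(C(=O)O)C(=O)O | intermediate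
7 | (3S)-3-(2-bromo-6-methoxyphenyl)-5-(trimethylsilyl)pent-4-ynoic acid | COc1cccc(Br)c1[C@H](C#C[Si](C)(C)C)CC(=O)O | intermediate
8 | mixed anhydride of acid 7 with isobutyl hydrogen carbonate, (3S) | COc1cccc(Br)c1[C@H](C#C[Si](C)(C)C)CC(=O)OC(=O)OCC(C)C | intermediate
9 | (4S)-4-(2-bromo-6-methoxyphenyl)-1-diazo-6-(trimethylsilyl)hex-5-yn-2-one | COc1cccc(Br)c1[C@H](C#C[Si](C)(C)C)CC(=O)C=[N+]=[N-] | intermediate
10 | (4S)-4-(2-bromo-6-methoxyphenyl)-6-(trimethylsilyl)hex-1-en-5-yn-1-one (ketene) | COc1cccc(Br)c1[C@H](C#C[Si](C)(C)C)CC=C=O | intermediate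
11 | (4S)-4-(2-bromo-6-methoxyphenyl)-N-methoxy-N-methyl-6-(trimethylsilyl)hex-5-ynamide | COc1cccc(Br)c1[C@H](C#C[Si](C)(C)C)CCC(=O)N(C)OC | intermediate
12 | (4R)-4-(2-lithio-6-methoxyphenyl)-N-methoxy-N-methyl-6-(trimethylsilyl)hex-5-ynamide (same spatial arrangement as 11) | COc1cccc([Li])c1[C@H](C#C[Si](C)(C)C)CCC(=O)N(C)OC | intermediate
13 | lithium (4R)-5-methoxy-1-[methoxy(methyl)amino]-4-[(trimethylsilyl)ethynyl]-1,2,3,4-tetrahydronaphthalen-1-olate (both C1 epimers) | COc1cccc2c1[C@H](C#C[Si](C)(C)C)CCC2(O[Li])N(C)OC | intermediate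
14 | (4R)-5-methoxy-4-[(trimethylsilyl)ethynyl]-3,4-dihydronaphthalen-1(2H)-one | COc1cccc2c1[C@H](C#C[Si](C)(C)C)CCC2=O | intermediate
15 | (4′R)-5′-methoxy-4′-[(trimethylsilyl)ethynyl]-3′,4′-dihydro-2′H-spiro[1,3-dioxolane-2,1′-naphthalene] | COc1cccc2c1[C@H](C#C[Si](C)(C)C)CCC21OCCO1 | intermediate
16 | 2-methoxybenzoyl chloride | COc1ccccc1C(=O)Cl | starting material
17 | trimethylsulfoxonium iodide | C[S+](C)(C)=O.[I-] | starting material
18 | dimethylsulfoxonium methylide | C=S(C)(C)=O | intermediate
19 | 2-(dimethyl-oxo-λ6-sulfanylidene)-1-(2-methoxyphenyl)ethan-1-one | COc1ccccc1C(=O)C=S(C)(C)=O | intermediate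
20 | 8-methoxy-4-[(4′R)-5′-methoxy-3′,4′-dihydro-2′H-spiro[1,3-dioxolane-2,1′-naphthalen]-4′-yl]-3-(trimethylsilyl)naphthalen-1-ol | COc1cccc2c1[C@H](c1c([Si](C)(C)C)cc(O)c3c(OC)cccc13)CCC21OCCO1 | intermediate
21 | (4S)-4-(4-hydroxy-5-methoxynaphthalen-1-yl)-5-methoxy-3,4-dihydronaphthalen-1(2H)-one | COc1cccc2c1[C@H](c1ccc(O)c3c(OC)cccc13)CCC2=O | intermediate
22 | (1S,4S)-4-(4-hydroxy-5-methoxynaphthalen-1-yl)-5-methoxy-1,2,3,4-tetrahydronaphthalen-1-ol | COc1cccc2c1[C@H](c1ccc(O)c3c(OC)cccc13)CC[C@@H]2O | target

**Step count**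

Total: 11 steps. Longest linear sequence: 10 steps (steps 1–7, 9, 10, 11); step 8 is the one-step side branch.

**Steps most likely to fail**

1. Step 9. Both alkyne substituents are bulky, so insertion may stall or take the opposite orientation, and the crowded C1′/C2′ junction may not form. The fallback closes ring C by a radical annulation that needs no silicon; it sets out from 15 and comes back at 21.
   - K2CO3 in MeOH removes the alkynyl silyl group to give the terminal alkyne (4′S)-4′-ethynyl-5′-methoxy-3′,4′-dihydro-2′H-spiro[1,3-dioxolane-2,1′-naphthalene] F1 (same spatial arrangement as 15).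
   - The radical partner is ethyl 2-bromo-3-(2-methoxyphenyl)-3-oxopropanoate F2, made from the commercial β-keto ester and NBS.
   - Visible-light photoredox coupling of F1 and F2 (fac-Ir(ppy)3, blue light, DMF) should add the keto-ester radical to the terminal alkyne carbon; the vinyl radical then cyclises onto the free ortho position of the anisoyl ring. This gives ethyl 1-hydroxy-8-methoxy-4-[(4′S)-5′-methoxy-3′,4′-dihydro-2′H-spiro[1,3-dioxolane-2,1′-naphthalen]-4′-yl]-2-naphthoate F3, with regiochemistry fixed by the radical addition.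
   - Aqueous HCl in THF hydrolyses the dioxolane to ethyl 1-hydroxy-8-methoxy-4-[(1S)-8-methoxy-4-oxo-1,2,3,4-tetrahydronaphthalen-1-yl]-2-naphthoate F4.
   - LiOH in aqueous THF gives 1-hydroxy-8-methoxy-4-[(1S)-8-methoxy-4-oxo-1,2,3,4-tetrahydronaphthalen-1-yl]-2-naphthoic acid F5.
   - Protodecarboxylation of this o-hydroxy acid (Cu2O, 1,10-phenanthroline, NMP/quinoline, heat) returns to 21.

2. Step 2. The two ortho substituents twist the aryl ring and crowd both faces of the alkene, so conversion may be slow or facial discrimination poor. The fallback gives up catalytic induction for classical resolution; it sets out from 3 and comes back at 7.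
   - (Trimethylsilyl)ethynylmagnesium bromide in THF adds in conjugate fashion to give racemic 5-[1-(2-bromo-6-methoxyphenyl)-3-(trimethylsilyl)prop-2-yn-1-yl]-2,2-dimethyl-1,3-dioxane-4,6-dione F6.
   - Heating in wet DMF passes through racemic 2-[1-(2-bromo-6-methoxyphenyl)-3-(trimethylsilyl)prop-2-yn-1-yl]propanedioic acid F7 (not isolated) to racemic 3-(2-bromo-6-methoxyphenyl)-5-(trimethylsilyl)pent-4-ynoic acid F8.
   - Crystallisation with 1-phenylethylamine (whichever enantiomer gives the less soluble salt of the (S)-acid) should give 1-phenylethylammonium (3S)-3-(2-bromo-6-methoxyphenyl)-5-(trimethylsilyl)pent-4-ynoate F9; acidification returns to 7.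

3. Step 10. Strong acid may protonate C1′ (para to the naphthol OH) and break or epimerise the C4–C1′ bond through a benzylic cation, or the C–Si cleavage may lag behind ketal hydrolysis. The fallback separates the two events and cleaves silicon by nucleophilic attack instead of ipso-protonation; it sets out from 20 and comes back at 21.
   - KOSiMe3 in wet DMSO at 70 °C (base-mediated protodesilylation, with the naphthoxide shielding C4–H from deprotonation) should give 8-methoxy-4-[(4′S)-5′-methoxy-3′,4′-dihydro-2′H-spiro[1,3-dioxolane-2,1′-naphthalen]-4′-yl]naphthalen-1-ol F10.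
   - Pyridinium p-toluenesulfonate in aqueous acetone then hydrolyses the dioxolane and returns to 21.

**Further compounds**

F1 | step 9 | (4′S)-4′-ethynyl-5′-methoxy-3′,4′-dihydro-2′H-spiro[1,3-dioxolane-2,1′-naphthalene] | COc1cccc2c1[C@H](C#C)CCC21OCCO1
F2 | step 9 | ethyl 2-bromo-3-(2-methoxyphenyl)-3-oxopropanoate | CCOC(=O)C(Br)C(=O)c1ccccc1OC
F3 | step 9 | ethyl 1-hydroxy-8-methoxy-4-[(4′S)-5′-methoxy-3′,4′-dihydro-2′H-spiro[1,3-dioxolane-2,1′-naphthalen]-4′-yl]-2-naphthoate | COc1cccc2c1[C@H](c1cc(C(=O)OCC)c(O)c3c(OC)cccc13)CCC21OCCO1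
F4 | step 9 | ethyl 1-hydroxy-8-methoxy-4-[(1S)-8-methoxy-4-oxo-1,2,3,4-tetrahydronaphthalen-1-yl]-2-naphthoate | COc1cccc2c1[C@H](c1cc(C(=O)OCC)c(O)c3c(OC)cccc13)CCC2=O
F5 | step 9 | 1-hydroxy-8-methoxy-4-[(1S)-8-methoxy-4-oxo-1,2,3,4-tetrahydronaphthalen-1-yl]-2-naphthoic acid | COc1cccc2c1[C@H](c1cc(C(=O)O)c(O)c3c(OC)cccc13)CCC2=O
F6 | step 2 | racemic 5-[1-(2-bromo-6-methoxyphenyl)-3-(trimethylsilyl)prop-2-yn-1-yl]-2,2-dimethyl-1,3-dioxane-4,6-dione | COc1cccc(Br)c1C(C#C[Si](C)(C)C)C1C(=O)OC(C)(C)OC1=O
F7 | step 2 | racemic 2-[1-(2-bromo-6-methoxyphenyl)-3-(trimethylsilyl)prop-2-yn-1-yl]propanedioic acid | COc1cccc(Br)c1C(C#C[Si](C)(C)C)C(C(=O)O)C(=O)O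
F8 | step 2 | racemic 3-(2-bromo-6-methoxyphenyl)-5-(trimethylsilyl)pent-4-ynoic acid | COc1cccc(Br)c1C(C#C[Si](C)(C)C)CC(=O)O
F9 | step 2 | 1-phenylethylammonium (3S)-3-(2-bromo-6-methoxyphenyl)-5-(trimethylsilyl)pent-4-ynoate (amine drawn without its configuration) | COc1cccc(Br)c1[C@H](C#C[Si](C)(C)C)CC(=O)[O-].CC([NH3+])c1ccccc1
F10 | step 10 | 8-methoxy-4-[(4′S)-5′-methoxy-3′,4′-dihydro-2′H-spiro[1,3-dioxolane-2,1′-naphthalen]-4′-yl]naphthalen-1-ol | COc1cccc2c1[C@H](c1ccc(O)c3c(OC)cccc13)CCC21OCCO1
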